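**Assumption:** the SMILES is read literally, i.e. the cis-fused hydroazulene (CH3-8a and H-3a on the same face, 3-OH and the 4-acyloxy group on the opposite face), (3R,3aS,4R,8aR). Small organometallic and alkylating agents (i-PrMgCl, MeI, CO2) are treated as reagents.

## Retrosynthetic overview

1. Target ⇒ late ester coupling of C15 diol 21 with O-TBS-isovanillic acid 30 (made from catechol), then desilylation.
2. Diol 21 ⇒ hydroxy enone 20 by chelation-controlled 1,2-reduction (sets C-4).
3. 20 ⇒ bromo diketone 17 by intramolecular samarium aldol: the cyclopentane is closed second, onto the existing seven-membered ring (sets the cis fusion and the tertiary carbinol).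
4. 17 ⇒ dienone 7 + Grignard reagent from bromo ketal 10 (asymmetric conjugate addition sets the quaternary centre).
5. 7 ⇒ 2,5-dimethylfuran + tetrabromoacetone ([4+3]; seven-membered ring formed first); 10 ⇒ 3-bromopropanoyl chloride + i-PrMgCl.

## Route

Step 1
Reactants: 1 2,5-dimethylfuran; 2 1,1,3,3-tetrabromopropan-2-one
Product: 4 (1R,5S)-1,5-dimethyl-8-oxabicyclo[3.2.1]oct-6-en-3-one (meso), via dibromo cycloadduct 3 (not isolated)
Conditions: Zn, B(OEt)3, THF, rt, dark; then Zn–Cu, NH4Cl, MeOH, rt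
Reagents that add atoms: none
Why: Zinc generates the oxyallyl cation from 2, which undergoes [4+3] cycloaddition across the electron-rich furan; Zn–Cu then removes the two α-bromines, and the product is meso, so no stereochemical issue arises.

Step 2
Reactants: 4 (1R,5S)-1,5-dimethyl-8-oxabicyclo[3.2.1]oct-6-en-3-one
Product: 5 (1R,5S)-1,5-dimethyl-8-oxabicyclo[3.2.1]octan-3-one (meso)
Conditions: H2 (1 atm), 10% Pd/C, EtOAc, rt
Reagents that add atoms: none
Why: Catalytic hydrogenation of the strained, unhindered bridge alkene leaves the ketone and the bridging ether untouched.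

Step 3
Reactants: 5 (1R,5S)-1,5-dimethyl-8-oxabicyclo[3.2.1]octan-3-one
Product: 7 3,6-dimethylcyclohepta-2,6-dien-1-one, via hydroxy enone 6 (not isolated)
Conditions: p-TsOH·H2O (10 mol %), PhH, reflux, Dean–Stark
Reagents that add atoms: none
Why: Acid-catalysed double β-elimination (retro-oxa-Michael opening of the tertiary bridge ether, then aldol-type dehydration of the tertiary β-hydroxy ketone) is driven by azeotropic water removal; it is the oxygen analogue of the tropinone-to-cycloheptadienone degradation.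

Step 4
Reactants: 8 3-bromopropanoyl chloride
Product: 9 1-bromo-4-methylpentan-3-one
Conditions: i-PrMgCl (1.0 equiv), CuI (5 mol %), THF, −78 °C; cold 1 M HCl
Reagents that add atoms: isopropylmagnesium chloride CC(C)[Mg]Cl
Why: Copper-catalysed Grignard acylation of the acid chloride at −78 °C stops at the ketone and does not touch the primary bromide.

Step 5
Reactants: 9 1-bromo-4-methylpentan-3-one
Product: 10 2-(2-bromoethyl)-5,5-dimethyl-2-(propan-2-yl)-1,3-dioxane
Conditions: neopentyl glycol, HC(OEt)3, p-TsOH (cat.), CH2Cl2, rt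
Reagents that add atoms: 2,2-dimethylpropane-1,3-diol OCC(C)(C)CO
Why: Acid-catalysed ketalisation with orthoformate as water scavenger masks the ketone as a 1,3-dioxane, the ketal type whose β-bromoethyl Grignard reagent is thermally stable.

Step 6
Reactants: 10 2-(2-bromoethyl)-5,5-dimethyl-2-(propan-2-yl)-1,3-dioxane; 7 3,6-dimethylcyclohepta-2,6-dien-1-one
Product: 13 (6R)-6-{2-[5,5-dimethyl-2-(propan-2-yl)-1,3-dioxan-2-yl]ethyl}-3,6-dimethylcyclohept-2-en-1-one, via Grignard reagent 11 (not isolated), via magnesium dienolate 12 (not isolated)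
Conditions: 10, Mg, THF, 40 °C; then Cu(OTf)2 (3 mol %), chiral C2-symmetric imidazolinium (NHC) salt (4 mol %), Et2O, −30 °C, slow addition of 7; NH4Cl aq
Reagents that add atoms: none
Why: Cu/NHC-catalysed asymmetric conjugate addition of the Grignard reagent to one of the two homotopic β-methyl enone units of the dienone; the ligand antipode is chosen so that the selected enone face gives the (R) quaternary centre, and the magnesium dienolate formed cannot add a second time.

Step 7
Reactants: 13 (6R)-6-{2-[5,5-dimethyl-2-(propan-2-yl)-1,3-dioxan-2-yl]ethyl}-3,6-dimethylcyclohept-2-en-1-one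
Product: 16 (6R,7RS)-7-bromo-6-{2-[5,5-dimethyl-2-(propan-2-yl)-1,3-dioxan-2-yl]ethyl}-3,6-dimethylcyclohept-2-en-1-one, via lithium dienolate 14 (not isolated), via TMS dienol ether 15 (not isolated)
Conditions: LDA, THF, −78 °C; TMSCl; then NBS, THF, −78 → 0 °C
Reagents that add atoms: N-bromosuccinimide O=C1CCC(=O)N1Br
Why: Kinetic deprotonation of the enone at the α′-CH2 (as with isophorone) gives the cross-conjugated dienolate, and bromination of its silyl enol ether is regiospecific at that carbon; the CHBr configuration is irrelevant because the carbon becomes an enolate in step 9.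

Step 8
Reactants: 16 (6R,7RS)-7-bromo-6-{2-[5,5-dimethyl-2-(propan-2-yl)-1,3-dioxan-2-yl]ethyl}-3,6-dimethylcyclohept-2-en-1-one
Product: 17 (6R,7RS)-7-bromo-3,6-dimethyl-6-(4-methyl-3-oxopentyl)cyclohept-2-en-1-one
Conditions: 1 M HCl, THF, rt
Reagents that add atoms: water O
Why: Acid-catalysed ketal hydrolysis; the α-bromo ketone has no β-hydrogen for HBr loss and the enone tolerates dilute acid.

Step 9
Reactants: 17 (6R,7RS)-7-bromo-3,6-dimethyl-6-(4-methyl-3-oxopentyl)cyclohept-2-en-1-one
Product: 20 (3R,3aR,8aR)-3-hydroxy-6,8a-dimethyl-3-(propan-2-yl)-2,3,3a,7,8,8a-hexahydroazulen-4(1H)-one, via samarium dienolate 18 (not isolated), via samarium aldolate 19 (not isolated)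
Conditions: SmI2 (2.2 equiv), THF, −78 °C; NH4Cl aq at −78 °C
Reagents that add atoms: none
Why: SmI2 reduces the C–Br bond to a regiodefined Sm(III) enolate that closes the cyclopentane by an intramolecular Reformatsky-type aldol onto the isopropyl ketone; the three-atom tether can only reach the enolate face it sits on (cis fusion, H-3a cis to CH3-8a), and Sm chelation between enolate oxygen and ketone places the new OH cis to the C-4 carbonyl with isopropyl on the convex face.

Step 10
Reactants: 20 (3R,3aR,8aR)-3-hydroxy-6,8a-dimethyl-3-(propan-2-yl)-2,3,3a,7,8,8a-hexahydroazulen-4(1H)-one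
Product: 21 (3R,3aS,4R,8aR)-6,8a-dimethyl-3-(propan-2-yl)-1,2,3,3a,4,7,8,8a-octahydroazulene-3,4-diol
Conditions: NaBH4, CeCl3·7H2O, MeOH, −78 °C
Reagents that add atoms: none
Why: Luche 1,2-reduction of the enone; with the 3-OH and the carbonyl held together by cerium, hydride enters from the open face flanked by H-3a (convex face of the cis-bicycle), giving the (4R) alcohol syn to the tertiary OH.

Step 11
Reactants: 22 benzene-1,2-diol (catechol)
Product: 23 2-methoxyphenol
Conditions: MeI (1.0 equiv), Li2CO3, DMF, 55 °C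
Reagents that add atoms: iodomethane CI
Why: Williamson mono-O-methylation; the weak lithium base ionises only one catechol OH, and the mono-ether is separated from traces of catechol and veratrole by extraction and distillation.

Step 12
Reactants: 23 2-methoxyphenol
Product: 24 2-methoxyphenyl acetate
Conditions: Ac2O, pyridine, DMAP (cat.), CH2Cl2, rt
Reagents that add atoms: acetic anhydride CC(=O)OC(C)=O
Why: O-Acetylation turns the phenol into a weak donor so that the methoxy group alone directs the next substitution.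

Step 13
Reactants: 24 2-methoxyphenyl acetate
Product: 25 5-bromo-2-methoxyphenyl acetate
Conditions: NBS, MeCN, 60 °C
Reagents that add atoms: N-bromosuccinimide O=C1CCC(=O)N1Br
Why: Electrophilic aromatic bromination occurs para to the methoxy group, the stronger donor, which fixes the isovanillic substitution pattern.

Step 14
Reactants: 25 5-bromo-2-methoxyphenyl acetate
Product: 26 5-bromo-2-methoxyphenol
Conditions: K2CO3 (0.1 equiv), MeOH, rt
Reagents that add atoms: none
Why: Base-catalysed transesterification (methanolysis) of the aryl acetate frees the phenol without touching the aryl bromide.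

Step 15
Reactants: 26 5-bromo-2-methoxyphenol
Product: 27 (5-bromo-2-methoxyphenoxy)(tert-butyl)dimethylsilane
Conditions: TBSCl, imidazole, DMF, rt
Reagents that add atoms: tert-butyldimethylsilyl chloride CC(C)(C)[Si](C)(C)Cl
Why: Silylation gives a phenol protecting group that survives organolithium chemistry and acylation and is later removed by fluoride without harming an ester.

Step 16
Reactants: 27 (5-bromo-2-methoxyphenoxy)(tert-butyl)dimethylsilane
Product: 30 3-[(tert-butyldimethylsilyl)oxy]-4-methoxybenzoic acid, via aryllithium 28 (not isolated), via lithium carboxylate 29 (not isolated)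
Conditions: n-BuLi, THF, −78 °C; CO2; 1 M HCl to pH 3, 0 °C
Reagents that add atoms: carbon dioxide O=C=O
Why: Bromine–lithium exchange followed by carboxylation; the silyl ether is meta to the lithiated carbon, so no silyl migration can occur.

Step 17
Reactants: 21 (3R,3aS,4R,8aR)-6,8a-dimethyl-3-(propan-2-yl)-1,2,3,3a,4,7,8,8a-octahydroazulene-3,4-diol; 30 3-[(tert-butyldimethylsilyl)oxy]-4-methoxybenzoic acid
Product: 32 (3R,3aS,4R,8aR)-3-hydroxy-6,8a-dimethyl-3-(propan-2-yl)-1,2,3,3a,4,7,8,8a-octahydroazulen-4-yl 3-[(tert-butyldimethylsilyl)oxy]-4-methoxybenzoate, via mixed anhydride 31 (not isolated)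
Conditions: 30, 2,4,6-Cl3C6H2COCl, Et3N, THF, rt; then 21, DMAP, PhMe, rt → 40 °C
Reagents that add atoms: none
Why: Yamaguchi esterification joins the two fragments; the DMAP-activated acyl group goes only to the secondary allylic OH because the tertiary OH next to isopropyl is too hindered, and no stereocentre is touched.

Step 18
Reactants: 32 (3R,3aS,4R,8aR)-3-hydroxy-6,8a-dimethyl-3-(propan-2-yl)-1,2,3,3a,4,7,8,8a-octahydroazulen-4-yl 3-[(tert-butyldimethylsilyl)oxy]-4-methoxybenzoate
Product: 33 (3R,3aS,4R,8aR)-3-hydroxy-6,8a-dimethyl-3-(propan-2-yl)-1,2,3,3a,4,7,8,8a-octahydroazulen-4-yl 3-hydroxy-4-methoxybenzoate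
Conditions: TBAF, AcOH (1:1), THF, 0 °C
Reagents that add atoms: none
Why: Fluoride-mediated desilylation of the aryl silyl ether, buffered with acetic acid so that the allylic benzoate neither migrates nor is cleaved.

## Compound list

1 | 2,5-dimethylfuran | Cc1ccc(C)o1 | starting material
2 | 1,1,3,3-tetrabromopropan-2-one | O=C(C(Br)Br)C(Br)Br | starting material
3 | 2,4-dibromo-1,5-dimethyl-8-oxabicyclo[3.2.1]oct-6-en-3-one (diastereomer mixture, not isolated) | CC12C=CC(C)(O1)C(Br)C(=O)C2Br | intermediate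
4 | (1R,5S)-1,5-dimethyl-8-oxabicyclo[3.2.1]oct-6-en-3-one (meso) | C[C@]12C=C[C@](C)(O1)CC(=O)C2 | intermediate
5 | (1R,5S)-1,5-dimethyl-8-oxabicyclo[3.2.1]octan-3-one (meso) | C[C@]12CC[C@](C)(O1)CC(=O)C2 | intermediate
6 | 6-hydroxy-3,6-dimethylcyclohept-2-en-1-one (racemic, not isolated) | CC1=CC(=O)CC(C)(O)CC1 | intermediate
7 | 3,6-dimethylcyclohepta-2,6-dien-1-one | CC1=CC(=O)C=C(C)CC1 | intermediate
8 | 3-bromopropanoyl chloride | O=C(Cl)CCBr | starting material
9 | 1-bromo-4-methylpentan-3-one | CC(C)C(=O)CCBr | intermediate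
10 | 2-(2-bromoethyl)-5,5-dimethyl-2-(propan-2-yl)-1,3-dioxane | CC(C)C1(CCBr)OCC(C)(C)CO1 | intermediate
11 | {2-[5,5-dimethyl-2-(propan-2-yl)-1,3-dioxan-2-yl]ethyl}magnesium bromide (not isolated) | CC(C)C1(CC[Mg]Br)OCC(C)(C)CO1 | intermediate
12 | bromomagnesium (3R)-3-{2-[5,5-dimethyl-2-(propan-2-yl)-1,3-dioxan-2-yl]ethyl}-3,6-dimethylcyclohepta-1,6-dien-1-olate (not isolated) | Br[Mg]OC1=C[C@@](C)(CCC2(C(C)C)OCC(C)(C)CO2)CCC(C)=C1 | intermediate
13 | (6R)-6-{2-[5,5-dimethyl-2-(propan-2-yl)-1,3-dioxan-2-yl]ethyl}-3,6-dimethylcyclohept-2-en-1-one | O=C1C=C(C)CC[C@](C)(CCC2(C(C)C)OCC(C)(C)CO2)C1 | intermediate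
14 | lithium (3R)-3-{2-[5,5-dimethyl-2-(propan-2-yl)-1,3-dioxan-2-yl]ethyl}-3,6-dimethylcyclohepta-1,6-dien-1-olate (not isolated) | [Li]OC1=C[C@@](C)(CCC2(C(C)C)OCC(C)(C)CO2)CCC(C)=C1 | intermediate
15 | {[(3R)-3-{2-[5,5-dimethyl-2-(propan-2-yl)-1,3-dioxan-2-yl]ethyl}-3,6-dimethylcyclohepta-1,6-dien-1-yl]oxy}trimethylsilane (not isolated) | C[Si](C)(C)OC1=C[C@@](C)(CCC2(C(C)C)OCC(C)(C)CO2)CCC(C)=C1 | intermediate
16 | (6R,7RS)-7-bromo-6-{2-[5,5-dimethyl-2-(propan-2-yl)-1,3-dioxan-2-yl]ethyl}-3,6-dimethylcyclohept-2-en-1-one | O=C1C=C(C)CC[C@](C)(CCC2(C(C)C)OCC(C)(C)CO2)C1Br | intermediate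
17 | (6R,7RS)-7-bromo-3,6-dimethyl-6-(4-methyl-3-oxopentyl)cyclohept-2-en-1-one | O=C1C=C(C)CC[C@](C)(CCC(=O)C(C)C)C1Br | intermediate
18 | diiodosamarium(III) (3R)-3,6-dimethyl-3-(4-methyl-3-oxopentyl)cyclohepta-1,6-dien-1-olate (not isolated) | I[Sm](I)OC1=C[C@@](C)(CCC(=O)C(C)C)CCC(C)=C1 | intermediate
19 | diiodosamarium(III) alkoxide of 20 at O-3 (not isolated) | O=C1C=C(C)CC[C@]2(C)CC[C@@](O[Sm](I)I)(C(C)C)[C@H]12 | intermediate
20 | (3R,3aR,8aR)-3-hydroxy-6,8a-dimethyl-3-(propan-2-yl)-2,3,3a,7,8,8a-hexahydroazulen-4(1H)-one | O=C1C=C(C)CC[C@]2(C)CC[C@@](O)(C(C)C)[C@H]12 | intermediate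
21 | (3R,3aS,4R,8aR)-6,8a-dimethyl-3-(propan-2-yl)-1,2,3,3a,4,7,8,8a-octahydroazulene-3,4-diol | O[C@@H]1C=C(C)CC[C@]2(C)CC[C@@](O)(C(C)C)[C@H]12 | intermediate
22 | benzene-1,2-diol (catechol) | Oc1ccccc1O | starting material
23 | 2-methoxyphenol | COc1ccccc1O | intermediate
24 | 2-methoxyphenyl acetate | COc1ccccc1OC(C)=O | intermediate
25 | 5-bromo-2-methoxyphenyl acetate | COc1ccc(Br)cc1OC(C)=O | intermediate
26 | 5-bromo-2-methoxyphenol | COc1ccc(Br)cc1O | intermediate
27 | (5-bromo-2-methoxyphenoxy)(tert-butyl)dimethylsilane | COc1ccc(Br)cc1O[Si](C)(C)C(C)(C)C | intermediate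
28 | {3-[(tert-butyldimethylsilyl)oxy]-4-methoxyphenyl}lithium (not isolated) | [Li]c1ccc(OC)c(O[Si](C)(C)C(C)(C)C)c1 | intermediate
29 | lithium 3-[(tert-butyldimethylsilyl)oxy]-4-methoxybenzoate (not isolated) | [Li+].[O-]C(=O)c1ccc(OC)c(O[Si](C)(C)C(C)(C)C)c1 | intermediate
30 | 3-[(tert-butyldimethylsilyl)oxy]-4-methoxybenzoic acid | COc1ccc(C(=O)O)cc1O[Si](C)(C)C(C)(C)C | intermediate
31 | 3-[(tert-butyldimethylsilyl)oxy]-4-methoxybenzoic 2,4,6-trichlorobenzoic anhydride (not isolated) | COc1ccc(C(=O)OC(=O)c2c(Cl)cc(Cl)cc2Cl)cc1O[Si](C)(C)C(C)(C)C | intermediate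
32 | (3R,3aS,4R,8aR)-3-hydroxy-6,8a-dimethyl-3-(propan-2-yl)-1,2,3,3a,4,7,8,8a-octahydroazulen-4-yl 3-[(tert-butyldimethylsilyl)oxy]-4-methoxybenzoate | COc1ccc(C(=O)O[C@@H]2C=C(C)CC[C@]3(C)CC[C@@](O)(C(C)C)[C@H]23)cc1O[Si](C)(C)C(C)(C)C | intermediate
33 | (3R,3aS,4R,8aR)-3-hydroxy-6,8a-dimethyl-3-(propan-2-yl)-1,2,3,3a,4,7,8,8a-octahydroazulen-4-yl 3-hydroxy-4-methoxybenzoate | COc1ccc(C(=O)O[C@@H]2C=C(C)CC[C@]3(C)CC[C@@](O)(C(C)C)[C@H]23)cc1O | target

## Step count and risks

Total step count: 18.
Longest linear sequence: 10 steps (1, 2, 3, 6, 7, 8, 9, 10, 17, 18).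

**Step 6** (enantioselective formation of the quaternary centre on a cross-conjugated dienone with a functionalised Grignard reagent; risks are modest ee and competing 1,2-addition). Fallback: starting again from 7 and 10, run the addition without a chiral ligand as a plain copper-catalysed Grignard conjugate addition (CuBr·SMe2 10 mol %, THF, −40 °C, NH4Cl work-up). This gives the racemic ketone, which is resolved by preparative chiral SFC. The (6R) enantiomer is 13, where the route is rejoined; the other enantiomer, (6S)-6-{2-[5,5-dimethyl-2-(propan-2-yl)-1,3-dioxan-2-yl]ethyl}-3,6-dimethylcyclohept-2-en-1-one F1, is discarded.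

**Step 9** (the samarium enolate may simply be protonated instead of attacking the hindered isopropyl ketone, or the aldolate may revert). Fallback: set out from 13, leave out the bromination, and hydrolyse the ketal (1 M HCl, THF) to (6R)-3,6-dimethyl-6-(4-methyl-3-oxopentyl)cyclohept-2-en-1-one F2. This is also the reduction by-product of a failed step 9, so that material can be recycled. F2 is cyclised under reversible, thermodynamically controlled base-mediated aldol conditions (KOt-Bu 0.2 equiv, t-BuOH/THF, 0 °C). Only the α′-enolate can close an unstrained fused five-membered ring onto the isopropyl ketone; the other aldol or Michael modes give bridged rings and revert. The route is rejoined at 20.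

**Step 10** (facial selectivity of the enone reduction). Fallback: set out from 20; if the reduction gives mainly the C-4 epimer, (3R,3aS,4S,8aR)-6,8a-dimethyl-3-(propan-2-yl)-1,2,3,3a,4,7,8,8a-octahydroazulene-3,4-diol F3, keep it and couple it with acid 30 under Mitsunobu conditions (PPh3, DIAD, PhMe, 0 °C → rt). This esterifies the secondary allylic alcohol with inversion and rejoins the route at 32.

## Further compounds

F1 | step 6 | (6S)-6-{2-[5,5-dimethyl-2-(propan-2-yl)-1,3-dioxan-2-yl]ethyl}-3,6-dimethylcyclohept-2-en-1-one | O=C1C=C(C)CC[C@@](C)(CCC2(C(C)C)OCC(C)(C)CO2)C1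
F2 | step 9 | (6R)-3,6-dimethyl-6-(4-methyl-3-oxopentyl)cyclohept-2-en-1-one | O=C1C=C(C)CC[C@](C)(CCC(=O)C(C)C)C1
F3 | step 10 | (3R,3aS,4S,8aR)-6,8a-dimethyl-3-(propan-2-yl)-1,2,3,3a,4,7,8,8a-octahydroazulene-3,4-diol | O[C@H]1C=C(C)CC[C@]2(C)CC[C@@](O)(C(C)C)[C@H]12
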